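**Retrosynthetic overview**
- Target ⇒ open-chain (2S,3S)-2-(4-hydroxy-3-methoxybenzyl)-3-(4-hydroxy-3,5-dimethoxybenzyl)butane-1,4-diol. The only ring made (saturated ring B of the tetralin) is closed last: direct dehydrogenation to the syringyl p-quinone methide, then Friedel–Crafts capture by C6 of the guaiacyl ring; no benzylic oxygen is pre-installed, and C1 is set here.
- Diol ⇒ (2S,3S)-dibenzylsuccinyl bis-imide: one LiAlH4 reduction removes both auxiliaries and both phenol pivalates.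
- Bis-imide ⇒ two (R)-4-benzyloxazolidinone imides: C8–C8' bond by crossed oxidative enolate coupling (laboratory counterpart of the β–β radical coupling); both stereocentres are auxiliary-controlled.
- Imides ⇒ dihydroferulic acid and sinapic acid (hydrogenation, O-pivaloylation, N-acylation).
- Ring order: no ring before step 8; ring B in step 8.

Assumption: lignan locants are used in the text (guaiacyl C6C3 unit C1 to C9, syringyl unit C1' to C9'); dihydroferulic acid, sinapic acid and (R)-4-benzyloxazolidin-2-one are taken as catalogue chemicals.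

**Step 1**
Reactants: 1 3-(4-hydroxy-3-methoxyphenyl)propanoic acid (dihydroferulic acid)
Product: 2 3-[3-methoxy-4-(pivaloyloxy)phenyl]propanoic acid
Conditions: PivCl (1.2 equiv), 2 M aq NaOH (2.3 equiv), THF–H2O, 0 °C, 1 h; then 1 M HCl to pH 2
Reagents that add atoms: pivaloyl chloride, CC(C)(C)C(Cl)=O
Why: Schotten–Baumann O-acylation, in which only the phenoxide is pivaloylated in aqueous base while the carboxylate stays free and the hindered aryl pivalate survives the cold dilute base; no stereocentre is involved.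

**Step 2**
Reactants: 2 3-[3-methoxy-4-(pivaloyloxy)phenyl]propanoic acid, 3 (R)-4-benzyloxazolidin-2-one
Product: 5 (R)-4-benzyl-3-{3-[3-methoxy-4-(pivaloyloxy)phenyl]propanoyl}oxazolidin-2-one, via guaiacyl mixed pivalic anhydride 4 (not isolated)
Conditions: PivCl (1.05 equiv), Et3N (2.5 equiv), THF, −20 °C, 1 h; then LiCl (1.1 equiv), 3 (1.0 equiv), −20 °C to rt, 4 h
Reagents that add atoms: none
Why: Mixed pivalic anhydride N-acylation of an Evans oxazolidinone (Et3N/LiCl activation), where nitrogen attacks the unhindered carbonyl of 4 and the aryl pivalate is too hindered to transfer; the auxiliary stereocentre is untouched.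

**Step 3**
Reactants: 6 sinapic acid, (E)-3-(4-hydroxy-3,5-dimethoxyphenyl)prop-2-enoic acid
Product: 7 3-(4-hydroxy-3,5-dimethoxyphenyl)propanoic acid
Conditions: H2 (1 atm), 10% Pd/C, MeOH, rt, 3 h
Reagents that add atoms: none
Why: Heterogeneous catalytic hydrogenation saturates only the cinnamic C=C; arene, acid and phenol are inert.

**Step 4**
Reactants: 7 3-(4-hydroxy-3,5-dimethoxyphenyl)propanoic acid
Product: 8 3-[3,5-dimethoxy-4-(pivaloyloxy)phenyl]propanoic acid
Conditions: PivCl (1.5 equiv), 2 M aq NaOH (2.6 equiv), THF–H2O, 0 °C to rt, 2 h; then 1 M HCl to pH 2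
Reagents that add atoms: pivaloyl chloride, CC(C)(C)C(Cl)=O
Why: Schotten–Baumann O-acylation of the electron-rich 2,6-dimethoxyphenoxide, which is slower than in step 1 because of the two flanking methoxy groups but selective for the same reason; no stereocentre is involved.

**Step 5**
Reactants: 8 3-[3,5-dimethoxy-4-(pivaloyloxy)phenyl]propanoic acid, 3 (R)-4-benzyloxazolidin-2-one
Product: 10 (R)-4-benzyl-3-{3-[3,5-dimethoxy-4-(pivaloyloxy)phenyl]propanoyl}oxazolidin-2-one, via syringyl mixed pivalic anhydride 9 (not isolated)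
Conditions: PivCl (1.05 equiv), Et3N (2.5 equiv), THF, −20 °C, 1 h; then LiCl (1.1 equiv), 3 (1.0 equiv), −20 °C to rt, 4 h
Reagents that add atoms: none
Why: Mixed pivalic anhydride N-acylation of an Evans oxazolidinone exactly as in step 2; the auxiliary stereocentre is untouched.

**Step 6**
Reactants: 5 (R)-4-benzyl-3-{3-[3-methoxy-4-(pivaloyloxy)phenyl]propanoyl}oxazolidin-2-one (3.0 equiv), 10 (R)-4-benzyl-3-{3-[3,5-dimethoxy-4-(pivaloyloxy)phenyl]propanoyl}oxazolidin-2-one (1.0 equiv)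
Product: 13 (2S,3S)-1,4-bis[(R)-4-benzyl-2-oxooxazolidin-3-yl]-2-[3-methoxy-4-(pivaloyloxy)benzyl]-3-[3,5-dimethoxy-4-(pivaloyloxy)benzyl]butane-1,4-dione, via guaiacyl imide lithium enolate 11 (not isolated), via syringyl imide lithium enolate 12 (not isolated)
Conditions: LiN(iPr)2 (1.05 equiv per imide), THF, −78 °C, 45 min; then TiCl4 (1.1 equiv per imide), −78 to 0 °C, 3 h; aq NH4Cl; chromatography
Reagents that add atoms: none
Why: Oxidative enolate coupling, run as the crossed version of the known homocoupling of N-(3-arylpropanoyl)oxazolidinone lithium enolates with TiCl4 (tetravalent titanium goes to trivalent titanium), in which each chelated Z-enolate forms the C8–C8' bond on the face opposite the C4 benzyl group of its own (R)-auxiliary so that both new stereocentres are S (matched, C2-like pairing), while the threefold excess of 5 sends about three quarters of 10 statistically into the crossed dimer, which is separated from the less polar homodimer of 5.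

**Step 7**
Reactants: 13 (2S,3S)-1,4-bis[(R)-4-benzyl-2-oxooxazolidin-3-yl]-2-[3-methoxy-4-(pivaloyloxy)benzyl]-3-[3,5-dimethoxy-4-(pivaloyloxy)benzyl]butane-1,4-dione
Product: 14 (2S,3S)-2-(4-hydroxy-3-methoxybenzyl)-3-(4-hydroxy-3,5-dimethoxybenzyl)butane-1,4-diol
Conditions: LiAlH4 (8 equiv), THF, 0 °C, 2 h; aq KNaC4H4O6 (Rochelle salt), then pH 5
Reagents that add atoms: none
Why: Exhaustive hydride reduction, in which LiAlH4 reduces both exocyclic imide carbonyls to CH2OH with release of the auxiliary and cleaves both aryl pivalates in the same operation, the C8 and C8' stereocentres passing unchanged as (2S,3S).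

**Step 8**
Reactants: 14 (2S,3S)-2-(4-hydroxy-3-methoxybenzyl)-3-(4-hydroxy-3,5-dimethoxybenzyl)butane-1,4-diol
Product: 16 (6S,7S,8R)-8-(4-hydroxy-3,5-dimethoxyphenyl)-6,7-bis(hydroxymethyl)-3-methoxy-5,6,7,8-tetrahydronaphthalen-2-ol, via syringyl para-quinone methide 15 (not isolated)
Conditions: DDQ (1.05 equiv), 1,4-dioxane, 10 °C to rt, 30 min; then 2 M aq HCl, 50 °C, 2 h
Reagents that add atoms: none
Why: Proposed new method: DDQ should dehydrogenate the more electron-rich, more easily oxidised 4-alkyl-2,6-dimethoxyphenol unit at benzylic C7' to quinone methide 15 in preference to the guaiacyl unit, and acid then turns 15 into a stabilised benzylic cation that is captured by C6 of the guaiacyl ring (para to its methoxy group) in an intramolecular Friedel–Crafts alkylation through a half-chair transition state with the aryl group and both CH2OH groups pseudo-equatorial, which sets C1 as R, trans to C2, while capture by the C9 hydroxyl or by water is reversible under the acid and funnels to the same tetralin; the closest known reaction types are the DDQ/acid oxidative cyclisation of 4-hydroxybenzyl-substituted dibenzylbutyrolactones to aryltetralins and the acid-induced conversion of lariciresinol-type ethers into isolariciresinol-type cyclolignans.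

**Compound list**
1 | 3-(4-hydroxy-3-methoxyphenyl)propanoic acid (dihydroferulic acid) | COc1cc(CCC(=O)O)ccc1O | starting material
2 | 3-[3-methoxy-4-(pivaloyloxy)phenyl]propanoic acid | COc1cc(CCC(=O)O)ccc1OC(=O)C(C)(C)C | intermediate
3 | (R)-4-benzyloxazolidin-2-one | O=C1N[C@H](Cc2ccccc2)CO1 | starting material
4 | 3-[3-methoxy-4-(pivaloyloxy)phenyl]propanoic pivalic anhydride (not isolated) | COc1cc(CCC(=O)OC(=O)C(C)(C)C)ccc1OC(=O)C(C)(C)C | intermediate
5 | (R)-4-benzyl-3-{3-[3-methoxy-4-(pivaloyloxy)phenyl]propanoyl}oxazolidin-2-one | COc1cc(CCC(=O)N2[C@H](Cc3ccccc3)COC2=O)ccc1OC(=O)C(C)(C)C | intermediate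
6 | sinapic acid, (E)-3-(4-hydroxy-3,5-dimethoxyphenyl)prop-2-enoic acid | COc1cc(/C=C/C(=O)O)cc(OC)c1O | starting material
7 | 3-(4-hydroxy-3,5-dimethoxyphenyl)propanoic acid | COc1cc(CCC(=O)O)cc(OC)c1O | intermediate
8 | 3-[3,5-dimethoxy-4-(pivaloyloxy)phenyl]propanoic acid | COc1cc(CCC(=O)O)cc(OC)c1OC(=O)C(C)(C)C | intermediate
9 | 3-[3,5-dimethoxy-4-(pivaloyloxy)phenyl]propanoic pivalic anhydride (not isolated) | COc1cc(CCC(=O)OC(=O)C(C)(C)C)cc(OC)c1OC(=O)C(C)(C)C | intermediate
10 | (R)-4-benzyl-3-{3-[3,5-dimethoxy-4-(pivaloyloxy)phenyl]propanoyl}oxazolidin-2-one | COc1cc(CCC(=O)N2[C@H](Cc3ccccc3)COC2=O)cc(OC)c1OC(=O)C(C)(C)C | intermediate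
11 | lithium (Z)-1-[(R)-4-benzyl-2-oxooxazolidin-3-yl]-3-[3-methoxy-4-(pivaloyloxy)phenyl]prop-1-en-1-olate (not isolated) | [Li]O/C(=C\Cc1ccc(OC(=O)C(C)(C)C)c(OC)c1)N1[C@H](Cc2ccccc2)COC1=O | intermediate
12 | lithium (Z)-1-[(R)-4-benzyl-2-oxooxazolidin-3-yl]-3-[3,5-dimethoxy-4-(pivaloyloxy)phenyl]prop-1-en-1-olate (not isolated) | [Li]O/C(=C\Cc1cc(OC)c(OC(=O)C(C)(C)C)c(OC)c1)N1[C@H](Cc2ccccc2)COC1=O | intermediate
13 | (2S,3S)-1,4-bis[(R)-4-benzyl-2-oxooxazolidin-3-yl]-2-[3-methoxy-4-(pivaloyloxy)benzyl]-3-[3,5-dimethoxy-4-(pivaloyloxy)benzyl]butane-1,4-dione | O=C(N1[C@H](Cc2ccccc2)COC1=O)[C@@H](Cc1ccc(OC(=O)C(C)(C)C)c(OC)c1)[C@H](Cc1cc(OC)c(OC(=O)C(C)(C)C)c(OC)c1)C(=O)N1[C@H](Cc2ccccc2)COC1=O | intermediate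
14 | (2S,3S)-2-(4-hydroxy-3-methoxybenzyl)-3-(4-hydroxy-3,5-dimethoxybenzyl)butane-1,4-diol | OC[C@@H](Cc1ccc(O)c(OC)c1)[C@H](Cc1cc(OC)c(O)c(OC)c1)CO | intermediate
15 | 4-[(2S,3S)-4-hydroxy-3-(4-hydroxy-3-methoxybenzyl)-2-(hydroxymethyl)butylidene]-2,6-dimethoxycyclohexa-2,5-dien-1-one (not isolated) | COC1=CC(=C[C@H](CO)[C@@H](CO)Cc2ccc(O)c(OC)c2)C=C(OC)C1=O | intermediate
16 | (6S,7S,8R)-8-(4-hydroxy-3,5-dimethoxyphenyl)-6,7-bis(hydroxymethyl)-3-methoxy-5,6,7,8-tetrahydronaphthalen-2-ol (CID70697973) | COc1cc2c(cc1O)[C@@H](c1cc(OC)c(O)c(OC)c1)[C@H](CO)[C@@H](CO)C2 | target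

**Totals**
Total step count: 8 steps.
Longest linear sequence: 6 steps (steps 3, 4, 5, 6, 7, 8, from 6 to 16).

**Three steps most likely to fail, each with a fallback**

Step 6 (crossed enolate coupling). The product distribution is statistical, three dimers must be separated, and the aryl pivalates must survive the enolates. Fallback: innate rather than statistical cross-selectivity through an imide/ester enolate heterocoupling. It sets out from 8 and 5. Acid 8 is esterified (MeI, K2CO3, DMF, rt) to methyl 3-[3,5-dimethoxy-4-(pivaloyloxy)phenyl]propanoate F1. A 1:1 mixture of F1 and 5 is deprotonated with LiN(iPr)2 (2.1 equiv, THF, −78 °C) to the ester lithium enolate, lithium (Z)-1-methoxy-3-[3,5-dimethoxy-4-(pivaloyloxy)phenyl]prop-1-en-1-olate F2, together with enolate 11. The mixture is oxidised with Fe(acac)3 (trivalent iron, 2 equiv, −78 °C to rt); the electronically different enolates pair preferentially with each other and give methyl (2S,3S)-4-[(R)-4-benzyl-2-oxooxazolidin-3-yl]-2-[3,5-dimethoxy-4-(pivaloyloxy)benzyl]-3-[3-methoxy-4-(pivaloyloxy)benzyl]-4-oxobutanoate F3. The auxiliary fixes C8; the C8' epimer is removed by chromatography. LiAlH4 reduction of F3 (THF, 0 °C) comes back to the route at 14.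

Step 8 (oxidative cyclisation). The risks are the choice between the two free phenols in the dehydrogenation and over-oxidation of the product phenols. Fallback: orthogonal phenol protection, so that only the syringyl phenol is free when the oxidant is added. It sets out from 1. O-Benzylation of the phenoxide (BnBr, NaOH, EtOH–H2O, reflux, then acid) gives 3-[4-(benzyloxy)-3-methoxyphenyl]propanoic acid F4. As in step 2, F4 is taken through 3-[4-(benzyloxy)-3-methoxyphenyl]propanoic pivalic anhydride F5 to (R)-4-benzyl-3-{3-[4-(benzyloxy)-3-methoxyphenyl]propanoyl}oxazolidin-2-one F6. Its enolate, lithium (Z)-1-[(R)-4-benzyl-2-oxooxazolidin-3-yl]-3-[4-(benzyloxy)-3-methoxyphenyl]prop-1-en-1-olate F7 (3 equiv), is coupled with enolate 12 under the conditions of step 6 to (2S,3S)-1,4-bis[(R)-4-benzyl-2-oxooxazolidin-3-yl]-2-[4-(benzyloxy)-3-methoxybenzyl]-3-[3,5-dimethoxy-4-(pivaloyloxy)benzyl]butane-1,4-dione F8. LiAlH4 (THF, 0 °C) removes the auxiliaries and the one pivalate but not the benzyl ether, giving (2S,3S)-2-[4-(benzyloxy)-3-methoxybenzyl]-3-(4-hydroxy-3,5-dimethoxybenzyl)butane-1,4-diol F9. DDQ then aq HCl, as in step 8, can now form only 4-[(2S,3S)-3-[4-(benzyloxy)-3-methoxybenzyl]-4-hydroxy-2-(hydroxymethyl)butylidene]-2,6-dimethoxycyclohexa-2,5-dien-1-one F10, which closes to [(1R,2S,3S)-7-(benzyloxy)-1-(4-hydroxy-3,5-dimethoxyphenyl)-6-methoxy-1,2,3,4-tetrahydronaphthalene-2,3-diyl]dimethanol F11. Hydrogenolysis (H2, 10% Pd/C, MeOH, rt) comes back to the route at 16.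

Step 7 (reductive removal of two hindered, α-branched imides). The risks are competing hydride attack at the ring carbonyl and incomplete cleavage. Fallback: hydrolytic instead of reductive removal of the auxiliaries. It sets out from 13. LiOH/H2O2 (THF–H2O, 0 °C to rt, Na2SO3 quench, then acid) cleaves both imides at the exocyclic carbonyl and both pivalates, giving (2S,3S)-2-(4-hydroxy-3-methoxybenzyl)-3-(4-hydroxy-3,5-dimethoxybenzyl)butanedioic acid F12. BH3·SMe2 (THF, 0 °C to rt) reduces the diacid and comes back to the route at 14.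

**Further compounds**
F1 | step 6 | methyl 3-[3,5-dimethoxy-4-(pivaloyloxy)phenyl]propanoate | COC(=O)CCc1cc(OC)c(OC(=O)C(C)(C)C)c(OC)c1
F2 | step 6 | lithium (Z)-1-methoxy-3-[3,5-dimethoxy-4-(pivaloyloxy)phenyl]prop-1-en-1-olate | [Li]O/C(OC)=C/Cc1cc(OC)c(OC(=O)C(C)(C)C)c(OC)c1
F3 | step 6 | methyl (2S,3S)-4-[(R)-4-benzyl-2-oxooxazolidin-3-yl]-2-[3,5-dimethoxy-4-(pivaloyloxy)benzyl]-3-[3-methoxy-4-(pivaloyloxy)benzyl]-4-oxobutanoate | O=C(N1[C@H](Cc2ccccc2)COC1=O)[C@@H](Cc1ccc(OC(=O)C(C)(C)C)c(OC)c1)[C@H](Cc1cc(OC)c(OC(=O)C(C)(C)C)c(OC)c1)C(=O)OC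
F4 | step 8 | 3-[4-(benzyloxy)-3-methoxyphenyl]propanoic acid | COc1cc(CCC(=O)O)ccc1OCc1ccccc1
F5 | step 8 | 3-[4-(benzyloxy)-3-methoxyphenyl]propanoic pivalic anhydride | COc1cc(CCC(=O)OC(=O)C(C)(C)C)ccc1OCc1ccccc1
F6 | step 8 | (R)-4-benzyl-3-{3-[4-(benzyloxy)-3-methoxyphenyl]propanoyl}oxazolidin-2-one | COc1cc(CCC(=O)N2[C@H](Cc3ccccc3)COC2=O)ccc1OCc1ccccc1
F7 | step 8 | lithium (Z)-1-[(R)-4-benzyl-2-oxooxazolidin-3-yl]-3-[4-(benzyloxy)-3-methoxyphenyl]prop-1-en-1-olate | [Li]O/C(=C\Cc1ccc(OCc2ccccc2)c(OC)c1)N1[C@H](Cc2ccccc2)COC1=O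
F8 | step 8 | (2S,3S)-1,4-bis[(R)-4-benzyl-2-oxooxazolidin-3-yl]-2-[4-(benzyloxy)-3-methoxybenzyl]-3-[3,5-dimethoxy-4-(pivaloyloxy)benzyl]butane-1,4-dione | O=C(N1[C@H](Cc2ccccc2)COC1=O)[C@@H](Cc1ccc(OCc2ccccc2)c(OC)c1)[C@H](Cc1cc(OC)c(OC(=O)C(C)(C)C)c(OC)c1)C(=O)N1[C@H](Cc2ccccc2)COC1=O
F9 | step 8 | (2S,3S)-2-[4-(benzyloxy)-3-methoxybenzyl]-3-(4-hydroxy-3,5-dimethoxybenzyl)butane-1,4-diol | OC[C@@H](Cc1ccc(OCc2ccccc2)c(OC)c1)[C@H](Cc1cc(OC)c(O)c(OC)c1)CO
F10 | step 8 | 4-[(2S,3S)-3-[4-(benzyloxy)-3-methoxybenzyl]-4-hydroxy-2-(hydroxymethyl)butylidene]-2,6-dimethoxycyclohexa-2,5-dien-1-one | COC1=CC(=C[C@H](CO)[C@@H](CO)Cc2ccc(OCc3ccccc3)c(OC)c2)C=C(OC)C1=O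
F11 | step 8 | [(1R,2S,3S)-7-(benzyloxy)-1-(4-hydroxy-3,5-dimethoxyphenyl)-6-methoxy-1,2,3,4-tetrahydronaphthalene-2,3-diyl]dimethanol | COc1cc2c(cc1OCc1ccccc1)[C@@H](c1cc(OC)c(O)c(OC)c1)[C@H](CO)[C@@H](CO)C2
F12 | step 7 | (2S,3S)-2-(4-hydroxy-3-methoxybenzyl)-3-(4-hydroxy-3,5-dimethoxybenzyl)butanedioic acid | OC(=O)[C@@H](Cc1ccc(O)c(OC)c1)[C@H](Cc1cc(OC)c(O)c(OC)c1)C(=O)O
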